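**Retrosynthetic overview** (chain numbered C1 = carbinol carbon on the oxazole to C6 = methyl)
- The target comes from its O-5 benzyl ether by hydrogenolysis; this from a C1 ketone/C3 alcohol by 1,3-syn reduction (sets C1); this from a 2-isoxazoline by N–O hydrogenolysis and imine hydrolysis.
- Key disconnection C1–C2: [3+2] cycloaddition of the bis-oxazole nitrile oxide (C1 at the acid oxidation level) with the terminal alkene C2=C3 of a C2–C6 fragment. The same event makes the C3–O bond and the C3 stereocentre.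
- Enabling feature: the C1(OH)–C2H2–C3(OH) 1,3-diol, lying between C4 of the 2,4-disubstituted oxazole and the oxygenated C4 of the chain, maps onto ring atoms C3/C4/C5/O1 of a 4,5-dihydro-1,2-oxazole. The allylic C4–O ether beside the alkene directs the face, and the ring masks O-1 and O-3 while O-4 is changed from silyl to myristoyl.
- Alkene fragment from ethyl (S)-lactate (C5, C6) by chelation-controlled vinyl addition (C4). Nitrile oxide from a bis-oxazole ester made by sp3–sp2 Suzuki coupling of two bought oxazoles.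
- Ring order: both oxazoles are bought; the only ring formed is the temporary isoxazoline (step 8), which is opened again in step 11.

Key step: step 8

Remark: the aldoxime of step 7 forms as an E/Z mixture; both isomers give the same nitrile oxide, so it is used unseparated (its SMILES shows the E isomer).

**Route**

Step 1
Reactants: 1 ethyl (2S)-2-hydroxypropanoate (ethyl (S)-lactate)
Product: 2 ethyl (2S)-2-(benzyloxy)propanoate
Conditions: BnOC(=NH)CCl3, TfOH (cat.), cyclohexane/CH2Cl2 2:1, rt
Reagents that add atoms: benzyl 2,2,2-trichloroacetimidate, N=C(OCc1ccccc1)C(Cl)(Cl)Cl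
Why: acid-catalysed trichloroacetimidate O-benzylation is base-free, so the α-stereocentre of the lactate should not epimerise.

Step 2
Reactants: 2 ethyl (2S)-2-(benzyloxy)propanoate
Product: 3 (2S)-2-(benzyloxy)propanal
Conditions: DIBAL-H (1.05 equiv), Et2O, −78 °C; Rochelle salt; used crude
Reagents that add atoms: none
Why: DIBAL-H partial reduction stops at the aldehyde because the tetrahedral aluminium hemiacetal is stable at −78 °C, and immediate use avoids racemisation of the α-alkoxy aldehyde.

Step 3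
Reactants: 3 (2S)-2-(benzyloxy)propanal
Product: 4 (3S,4S)-4-(benzyloxy)pent-1-en-3-ol
Conditions: MgBr2·OEt2, CH2Cl2, −78 °C; then CH2=CHMgBr (THF), −78 °C; aq NH4Cl
Reagents that add atoms: vinylmagnesium bromide, C=C[Mg]Br
Why: Grignard addition under Cram-chelate control (Mg bridges C=O and the benzyl ether oxygen) should deliver vinyl to the face opposite the methyl group and give the syn (3S,4S) alcohol; the minor anti isomer is to be removed by chromatography.

Step 4
Reactants: 4 (3S,4S)-4-(benzyloxy)pent-1-en-3-ol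
Product: 5 {[(3S,4S)-4-(benzyloxy)pent-1-en-3-yl]oxy}(tert-butyl)dimethylsilane
Conditions: TBSCl, imidazole, DMF, rt
Reagents that add atoms: tert-butyldimethylsilyl chloride, CC(C)(C)[Si](C)(C)Cl
Why: standard imidazole-promoted silylation gives the allylic silyl ether that the cycloaddition needs for facial control.

Step 5
Reactants: 6 methyl 2-(chloromethyl)-1,3-oxazole-4-carboxylate; 7 5-(4,4,5,5-tetramethyl-1,3,2-dioxaborolan-2-yl)-2-[tri(propan-2-yl)silyl]-1,3-oxazole
Product: 9 methyl 2-(1,3-oxazol-5-ylmethyl)-1,3-oxazole-4-carboxylate, via C2-silylated bis-oxazole ester 8 (not isolated)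
Conditions: Pd(dppf)Cl2 (5 mol %), K3PO4, 1,4-dioxane/H2O 10:1, 70 °C; then 2 M aq HCl to pH 1, rt
Reagents that add atoms: none
Why: Suzuki–Miyaura coupling of a benzylic-type C(sp3)–Cl bond with a heteroaryl boronate whose C2 silyl group blocks the acidic oxazole C2 position, followed by acid protodesilylation.

Step 6
Reactants: 9 methyl 2-(1,3-oxazol-5-ylmethyl)-1,3-oxazole-4-carboxylate
Product: 10 2-(1,3-oxazol-5-ylmethyl)-1,3-oxazole-4-carbaldehyde
Conditions: DIBAL-H (1.1 equiv), CH2Cl2, −78 °C; Rochelle salt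
Reagents that add atoms: none
Why: DIBAL-H reduction of an oxazole-4-carboxylate should stop at the aldehyde because the neighbouring ring nitrogen chelates and stabilises the tetrahedral aluminate at −78 °C.

Step 7
Reactants: 10 2-(1,3-oxazol-5-ylmethyl)-1,3-oxazole-4-carbaldehyde
Product: 11 N-{[2-(1,3-oxazol-5-ylmethyl)-1,3-oxazol-4-yl]methylidene}hydroxylamine (aldoxime, E/Z mixture)
Conditions: NH2OH·HCl, NaOAc, EtOH/H2O, rt
Reagents that add atoms: hydroxylamine hydrochloride, Cl.NO
Why: oxime condensation of an aldehyde under buffered conditions; the N–O unit brought in here becomes the isoxazoline N–O and later the C3 oxygen.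

Step 8
Reactants: 11 aldoxime (1.5 equiv); 5 {[(3S,4S)-4-(benzyloxy)pent-1-en-3-yl]oxy}(tert-butyl)dimethylsilane
Product: 14 (5S)-5-[(1R,2S)-2-(benzyloxy)-1-{[tert-butyl(dimethyl)silyl]oxy}propyl]-3-[2-(1,3-oxazol-5-ylmethyl)-1,3-oxazol-4-yl]-4,5-dihydro-1,2-oxazole, via hydroximoyl chloride 12 (not isolated), via nitrile oxide 13 (not isolated)
Conditions: 11, NCS, DMF, rt; then 5, Et2O, Et3N added over 8 h by syringe pump, 0 °C to rt
Reagents that add atoms: none
Why: NCS converts the aldoxime into hydroximoyl chloride 12, slow addition of Et3N dehydrochlorinates it to nitrile oxide 13, and this 1,3-dipole adds in a concerted suprafacial [3+2] fashion to the terminal alkene of 5, forming the oxazolyl-carbon–CH2 bond and the O–CH bond in one event. The closest known reaction type is the Huisgen nitrile oxide cycloaddition to α-alkoxy terminal alkenes, as used in isoxazoline ("masked aldol") routes to 2-deoxy sugars. The 4,5-dihydro-1,2-oxazole ring closes by intermolecular cycloaddition (both σ-bonds formed together), with the oxygen terminus going to the substituted alkene carbon so that only the 5-substituted isoxazoline should form. The new stereocentre (ring C5, later the C3 carbinol) is controlled by the adjacent silyloxy-bearing carbon through the inside-alkoxy effect: in the transition state the OTBS group lies inside, the CH(OBn)CH3 group anti to the incoming dipole and H outside, which should give the anti (erythro) adduct, i.e. (5S). The step needs regioselectivity, secured by the monosubstituted alkene, facial selectivity, secured by keeping O-4 as an ether and not yet as the ester, and suppression of furoxan formation, secured by generating 13 slowly in the presence of the alkene. Both oxime isomers converge on the same linear nitrile oxide, and the minor C5 epimer is to be removed by chromatography.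

Step 9
Reactants: 14 silyl-protected isoxazoline
Product: 15 (1R,2S)-2-(benzyloxy)-1-{(5S)-3-[2-(1,3-oxazol-5-ylmethyl)-1,3-oxazol-4-yl]-4,5-dihydro-1,2-oxazol-5-yl}propan-1-ol
Conditions: HF·pyridine, pyridine, THF, 0 °C to rt
Reagents that add atoms: none
Why: buffered fluoride desilylation frees only O-4, because O-1 and O-3 are still tied up in the isoxazoline ring and O-5 is a benzyl ether.

Step 10
Reactants: 15 isoxazoline alcohol
Product: 16 (1R,2S)-2-(benzyloxy)-1-{(5S)-3-[2-(1,3-oxazol-5-ylmethyl)-1,3-oxazol-4-yl]-4,5-dihydro-1,2-oxazol-5-yl}propyl tetradecanoate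
Conditions: C13H27COCl, pyridine, DMAP (cat.), CH2Cl2, 0 °C to rt
Reagents that add atoms: tetradecanoyl chloride, CCCCCCCCCCCCCC(=O)Cl
Why: DMAP-catalysed acylation of the only free hydroxyl places the myristate on O-4 with retention of configuration.

Step 11
Reactants: 16 isoxazoline myristate
Product: 18 (2S,3S,4S)-2-(benzyloxy)-4-hydroxy-6-oxo-6-[2-(1,3-oxazol-5-ylmethyl)-1,3-oxazol-4-yl]hexan-3-yl tetradecanoate, via β-hydroxy imine 17 (not isolated)
Conditions: Raney Ni (W-2), H2 (1 atm), B(OH)3, MeOH/H2O 5:1, rt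
Reagents that add atoms: water, O
Why: hydrogenolysis of the weak isoxazoline N–O bond gives the β-hydroxy imine, which boric acid-buffered water hydrolyses to the ketone before the C=N bond can be reduced; the C3 stereocentre is untouched (the descriptor at the ester carbon changes from R to S only through CIP priorities).

Step 12
Reactants: 18 β-hydroxy ketone
Product: 20 (2S,3S,4S,6R)-2-(benzyloxy)-4,6-dihydroxy-6-[2-(1,3-oxazol-5-ylmethyl)-1,3-oxazol-4-yl]hexan-3-yl tetradecanoate, via diethylboron chelate 19 (not isolated)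
Conditions: Et2BOMe, THF/MeOH 4:1, −78 °C; NaBH4, −78 °C; MeOH/pH 7 buffer quench, repeated evaporation from MeOH
Reagents that add atoms: none
Why: Narasaka–Prasad reduction, in which the diethylboron chelate between the C3 oxygen and the C1 ketone fixes a half-chair and external hydride adds axially, should give the 1,3-syn diol and hence (R) at the oxazolyl carbinol.

Step 13
Reactants: 20 syn-diol benzyl ether
Product: 21 (2S,3R,4S,6R)-2,4,6-trihydroxy-6-[2-(1,3-oxazol-5-ylmethyl)-1,3-oxazol-4-yl]hexan-3-yl tetradecanoate (target)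
Conditions: H2 (1 atm), Pd(OH)2/C, EtOAc, rt
Reagents that add atoms: none
Why: neutral hydrogenolysis of the benzyl ether frees O-5 without acid or base, so the myristate should stay on O-4 and the oxazoles and carbinols are left intact.

**Compound list**

1 | ethyl (2S)-2-hydroxypropanoate | CCOC(=O)[C@H](C)O | starting material
2 | ethyl (2S)-2-(benzyloxy)propanoate | CCOC(=O)[C@H](C)OCc1ccccc1 | intermediate
3 | (2S)-2-(benzyloxy)propanal | O=C[C@H](C)OCc1ccccc1 | intermediate
4 | (3S,4S)-4-(benzyloxy)pent-1-en-3-ol | C=C[C@H](O)[C@H](C)OCc1ccccc1 | intermediate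
5 | {[(3S,4S)-4-(benzyloxy)pent-1-en-3-yl]oxy}(tert-butyl)dimethylsilane | C=C[C@H](O[Si](C)(C)C(C)(C)C)[C@H](C)OCc1ccccc1 | intermediate
6 | methyl 2-(chloromethyl)-1,3-oxazole-4-carboxylate | COC(=O)c1coc(CCl)n1 | starting material
7 | 5-(4,4,5,5-tetramethyl-1,3,2-dioxaborolan-2-yl)-2-[tri(propan-2-yl)silyl]-1,3-oxazole | CC(C)[Si](C(C)C)(C(C)C)c1ncc(B2OC(C)(C)C(C)(C)O2)o1 | starting material
8 | methyl 2-({2-[tri(propan-2-yl)silyl]-1,3-oxazol-5-yl}methyl)-1,3-oxazole-4-carboxylate | COC(=O)c1coc(Cc2cnc([Si](C(C)C)(C(C)C)C(C)C)o2)n1 | intermediate (not isolated)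
9 | methyl 2-(1,3-oxazol-5-ylmethyl)-1,3-oxazole-4-carboxylate | COC(=O)c1coc(Cc2cnco2)n1 | intermediate
10 | 2-(1,3-oxazol-5-ylmethyl)-1,3-oxazole-4-carbaldehyde | O=Cc1coc(Cc2cnco2)n1 | intermediate
11 | (E)-N-{[2-(1,3-oxazol-5-ylmethyl)-1,3-oxazol-4-yl]methylidene}hydroxylamine (used as E/Z mixture) | O/N=C/c1coc(Cc2cnco2)n1 | intermediate
12 | (Z)-N-hydroxy-2-(1,3-oxazol-5-ylmethyl)-1,3-oxazole-4-carboximidoyl chloride | O/N=C(\Cl)c1coc(Cc2cnco2)n1 | intermediate (not isolated)
13 | 2-(1,3-oxazol-5-ylmethyl)-1,3-oxazole-4-carbonitrile oxide | [O-][N+]#Cc1coc(Cc2cnco2)n1 | intermediate (not isolated)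
14 | (5S)-5-[(1R,2S)-2-(benzyloxy)-1-{[tert-butyl(dimethyl)silyl]oxy}propyl]-3-[2-(1,3-oxazol-5-ylmethyl)-1,3-oxazol-4-yl]-4,5-dihydro-1,2-oxazole | CC(C)(C)[Si](C)(C)O[C@H]([C@H](C)OCc1ccccc1)[C@@H]1CC(=NO1)c1coc(Cc2cnco2)n1 | intermediate
15 | (1R,2S)-2-(benzyloxy)-1-{(5S)-3-[2-(1,3-oxazol-5-ylmethyl)-1,3-oxazol-4-yl]-4,5-dihydro-1,2-oxazol-5-yl}propan-1-ol | O[C@H]([C@H](C)OCc1ccccc1)[C@@H]1CC(=NO1)c1coc(Cc2cnco2)n1 | intermediate
16 | (1R,2S)-2-(benzyloxy)-1-{(5S)-3-[2-(1,3-oxazol-5-ylmethyl)-1,3-oxazol-4-yl]-4,5-dihydro-1,2-oxazol-5-yl}propyl tetradecanoate | CCCCCCCCCCCCCC(=O)O[C@H]([C@H](C)OCc1ccccc1)[C@@H]1CC(=NO1)c1coc(Cc2cnco2)n1 | intermediate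
17 | (2S,3S,4S)-2-(benzyloxy)-4-hydroxy-6-imino-6-[2-(1,3-oxazol-5-ylmethyl)-1,3-oxazol-4-yl]hexan-3-yl tetradecanoate | CCCCCCCCCCCCCC(=O)O[C@H]([C@H](C)OCc1ccccc1)[C@@H](O)CC(=N)c1coc(Cc2cnco2)n1 | intermediate (not isolated)
18 | (2S,3S,4S)-2-(benzyloxy)-4-hydroxy-6-oxo-6-[2-(1,3-oxazol-5-ylmethyl)-1,3-oxazol-4-yl]hexan-3-yl tetradecanoate | CCCCCCCCCCCCCC(=O)O[C@H]([C@H](C)OCc1ccccc1)[C@@H](O)CC(=O)c1coc(Cc2cnco2)n1 | intermediate
19 | (2S,3S,4S)-2-(benzyloxy)-4-[(diethylboranyl)oxy]-6-oxo-6-[2-(1,3-oxazol-5-ylmethyl)-1,3-oxazol-4-yl]hexan-3-yl tetradecanoate | CCCCCCCCCCCCCC(=O)O[C@H]([C@H](C)OCc1ccccc1)[C@@H](OB(CC)CC)CC(=O)c1coc(Cc2cnco2)n1 | intermediate (not isolated)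
20 | (2S,3S,4S,6R)-2-(benzyloxy)-4,6-dihydroxy-6-[2-(1,3-oxazol-5-ylmethyl)-1,3-oxazol-4-yl]hexan-3-yl tetradecanoate | CCCCCCCCCCCCCC(=O)O[C@H]([C@H](C)OCc1ccccc1)[C@@H](O)C[C@@H](O)c1coc(Cc2cnco2)n1 | intermediate
21 | (2S,3R,4S,6R)-2,4,6-trihydroxy-6-[2-(1,3-oxazol-5-ylmethyl)-1,3-oxazol-4-yl]hexan-3-yl tetradecanoate | CCCCCCCCCCCCCC(=O)O[C@H]([C@H](C)O)[C@@H](O)C[C@@H](O)c1coc(Cc2cnco2)n1 | target

**Step count and risks**

Total step count: 13. Longest linear sequence: 10 steps (steps 1–4 and 8–13, from ethyl (S)-lactate).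

Steps most likely to fail:

1. Step 8. What may go wrong: weak facial discrimination, because the inside-alkoxy bias of an open-chain allylic silyl ether is only moderate, and dimerisation of the nitrile oxide to the furoxan before it meets the hindered alkene.
   Fallback (sets out from 4 and 10, comes back at 20): the same C1–C2 bond is made by a boron aldol reaction instead. Alcohol 4 is acylated with tetradecanoyl chloride (pyridine, DMAP) to (3S,4S)-4-(benzyloxy)pent-1-en-3-yl tetradecanoate F1. Wacker–Tsuji oxidation (PdCl2, CuCl, O2, DMF/H2O) should give the methyl ketone (3R,4S)-4-(benzyloxy)-2-oxopentan-3-yl tetradecanoate F2. Cy2BCl/Et3N (Et2O, −78 to 0 °C) enolises on the methyl side to (3R,4S)-4-(benzyloxy)-2-[(dicyclohexylboranyl)oxy]pent-1-en-3-yl tetradecanoate F3. This adds to aldehyde 10 at −78 °C under 1,5-anti induction from the β-benzyloxy group, giving the boron aldolate (2S,3R,6R)-2-(benzyloxy)-6-[(dicyclohexylboranyl)oxy]-4-oxo-6-[2-(1,3-oxazol-5-ylmethyl)-1,3-oxazol-4-yl]hexan-3-yl tetradecanoate F4. LiBH4 added to the same flask at −78 °C should reduce the chelated aldolate to the 1,3-syn diol, and a pH 7-buffered H2O2 work-up gives 20, which goes on through step 13.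

2. Step 5. What may go wrong: protodeboronation of the 5-oxazolyl boronate, hydrolysis of the chloromethyl group or of the methyl ester in the aqueous base, and over-alkylation at the acidic bis-azolyl methylene.
   Fallback (sets out from 6, comes back at 9): the polarity of the coupling is reversed and made anhydrous. Zinc dust/LiCl in THF inserts into the C–Cl bond of 6 to give [4-(methoxycarbonyl)-1,3-oxazol-2-yl]methylzinc chloride F5. A Negishi coupling with purchased 5-bromo-1,3-oxazole (Pd(OAc)2/SPhos, THF, rt to 50 °C) then gives 9 directly, with no silyl group to remove.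

3. Step 12. What may go wrong: 1,2-migration of the myristoyl group from O-4 to the neighbouring oxygen under the borohydride/methoxide medium, and erosion of 1,3-syn control if the oxazole nitrogen competes for boron.
   Fallback (sets out from 18, comes back at 20): stereocontrol is moved from the substrate chelate to the catalyst by a Noyori asymmetric transfer hydrogenation of the heteroaryl ketone. RuCl[(R,R)-TsDPEN](p-cymene), HCO2H/Et3N 5:2, rt should give the (R)-carbinol in a mildly acidic, boron-free and alkoxide-free medium. This fallback makes no new compound (F0).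

Further compounds
F1 | step 8 | (3S,4S)-4-(benzyloxy)pent-1-en-3-yl tetradecanoate | C=C[C@H](OC(=O)CCCCCCCCCCCCC)[C@H](C)OCc1ccccc1
F2 | step 8 | (3R,4S)-4-(benzyloxy)-2-oxopentan-3-yl tetradecanoate | CC(=O)[C@H](OC(=O)CCCCCCCCCCCCC)[C@H](C)OCc1ccccc1
F3 | step 8 | (3R,4S)-4-(benzyloxy)-2-[(dicyclohexylboranyl)oxy]pent-1-en-3-yl tetradecanoate | C=C(OB(C1CCCCC1)C1CCCCC1)[C@H](OC(=O)CCCCCCCCCCCCC)[C@H](C)OCc1ccccc1
F4 | step 8 | (2S,3R,6R)-2-(benzyloxy)-6-[(dicyclohexylboranyl)oxy]-4-oxo-6-[2-(1,3-oxazol-5-ylmethyl)-1,3-oxazol-4-yl]hexan-3-yl tetradecanoate | CCCCCCCCCCCCCC(=O)O[C@H]([C@H](C)OCc1ccccc1)C(=O)C[C@@H](OB(C1CCCCC1)C1CCCCC1)c1coc(Cc2cnco2)n1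
F5 | step 5 | [4-(methoxycarbonyl)-1,3-oxazol-2-yl]methylzinc chloride | COC(=O)c1coc(C[Zn]Cl)n1
F0 | step 12 | none | none
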